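## The problem

Marchantin H is an 18-membered cyclophane in which four benzene rings are joined in a cycle by two diaryl ether oxygens (ring A–O–ring B and ring C–O–ring D) and two CH2–CH2 bridges (ring B to ring C and ring D to ring A). It has no stereocentre, so nothing has to be set or relayed; the task is connectivity, regiochemistry and ring closure. Ring A is a 1,2,4-trisubstituted phenol, ring B a para-phenylene, ring C a catechol and ring D a meta-phenylene. The ether oxygen of ring C sits at C2 between the C3 oxygen and the C1 ethylene bridge. A metal-mediated aryl ether coupling at this flanked oxygen meets a hindered phenol on one side and, on the other, a ring D that has no acceptor group for nucleophilic aromatic substitution. The free catechol and the ring A phenol are easily oxidised, above all under basic copper conditions, so they stay masked until the last step; the aryl bromide needed for ring closure must not meet organolithium reagents or hydrogenation catalysts. The opening lies in ring D: it carries only the ether oxygen at C1 and the bridge CH2 at C3, while C2, C4, C5 and C6 are CH. Such a ring can be grown on the oxygen from a two-carbon alkyne (C1, C2) and a four-carbon diene (C3 to C6) that carries the bridge on its terminus.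

## Retrosynthesis

**29 to 28.** The three O–H groups of 29 are traced back to O–CH3 groups in the trimethyl ether 28. The methyl groups are already present in the commercial aldehydes 5 and 15, so this masking costs no step on the way in. The forward reaction must cleave three aryl methyl ethers and leave two diaryl ethers intact, which is what BBr3 does.

**28 to 27.** The macrocycle is opened at the aryl C–O bond between ring A and the ring B oxygen, giving phenol bromide 27. Cutting the other ether would place the ring closure at the flanked ring C oxygen. Cutting a CH2–CH2 bridge would need an olefination–hydrogenation pair or an extrusion after ring closure. The ring A/ring B ether joins a para-alkyl phenol to a 3-bromo-4-methoxyphenyl unit, a pairing well suited to copper-mediated Ullmann etherification. The forward step must favour 18-membered ring closure over oligomerisation, so it is run at high dilution.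

**27 to 26.** The ring B phenol is masked as its MOM ether in 26. This oxygen has to be inert while the ring C phenol is vinylated, through n-BuLi and through prolonged heating, and then be freed without touching the methyl ethers. An acetal that leaves in methanolic acid meets all of these. The bromide is placed on ring A and not on ring B because the ring B/ring C half must pass through an organolithium step.

**26 to 14 and 24 (key disconnection).** Ring D is taken apart at two C–C bonds, C1–C6 and C2–C3 in the numbering above. This leaves C1 and C2 as the ethynyl group on the ring C oxygen of alkynyl ether 14, and C3 to C6 as the diene of 2-pyrone 24 with the bridge to ring A on C6. In the forward direction a Diels–Alder reaction gives bridged lactone 25, which loses CO2. The neighbouring cut, the ring C O–ring D C bond, is the hindered, unactivated coupling described above. The ring D cut avoids it, since the C–O bond already exists in 14. The two precursors are of equal size, each holds two of the four rings, and neither holds a ring junction that is hard to make. The forward reaction must give the meta orientation and run at a temperature that 14 tolerates.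

**14 to 11 to 8 and 9.** The O–C(sp) bond of 14 goes back to the (E)-1,2-dichlorovinyl ether 11 and from there to phenol 8 and trichloroethylene 9. The electrophile that the phenoxide meets is dichloroacetylene 10, formed in the flask. It is linear and small, so bond formation at the crowded oxygen is an addition, not a coupling. Two equivalents of n-BuLi then turn 11 into 14.

**8 to 7 to 4 and 5; 4 to 2 to 1.** The CH2–CH2 bridge between rings B and C is cut as a C=C bond (stilbene 7) into phosphonium salt 4 and 2-hydroxy-3,4-dimethoxybenzaldehyde 5. Aldehyde 5 has the full ring C oxygen pattern with the one phenol that is needed free. Salt 4 comes from 4-hydroxybenzyl alcohol 1 through MOM ether 2. The double-bond geometry of 7 does not matter because hydrogenation removes it.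

**24 to 23 to 22 to 20 and 21.** The ring O–C6 bond of the pyrone is cut to give the (Z)-enynoic acid 23 (6-endo lactonisation). The sp–sp2 bond of its ester 22 is cut to alkyne 20 and ethyl (Z)-3-iodoacrylate 21 (Sonogashira coupling). The ester is chosen over the free iodo acid because the free acid tends to cyclise in the 5-exo sense under palladium–copper coupling conditions. The vinyl iodide couples at room temperature, where the ring A bromide is inert.

**20 to 17 and 18; 17 to 16 to 15.** The benzylic C–C bond of 20 is cut to benzylic bromide 17 and a propargyl unit from propargyl bromide 18, used as allenylmagnesium bromide 19. Bromide 17 comes from 3-bromo-4-methoxybenzaldehyde 15 through alcohol 16. The ring A bromine and methoxy group are present from the start and are carried as spectators.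

## Roads not taken

**Alternative 1:** The CH2–CH2 bond between rings B and C of marchantin H trimethyl ether A2 (the same compound as 28) is cut and replaced by a CH2–SO2–CH2 unit, giving the 19-membered dibenzylic sulfone A1. In the forward direction, flash vacuum pyrolysis of A1 expels SO2 and the two benzylic carbons join, contracting the ring to 18 members.
- Merits: the ring is closed one stage earlier by sulfur alkylation, which is forgiving for large rings; the C–C bond forms without a catalyst and leaves no functional group; only demethylation follows the key step.
- Weak points: both diaryl ethers, the flanked ring C–O–ring D one included, must first be made by intermolecular aryl etherification. Rings B and C each need a benzylic handle, followed by sulfide formation and oxidation. A1 is a heavy, polar compound that has to be sublimed into a hot tube, and the benzylic radical pair on electron-rich rings can disproportionate instead of recombining.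
- Comparison: Alternative 1 is at least as good in the reliability of its ring closure and has a shorter end game. The chosen plan has no coupling at the hindered oxygen, uses ordinary glassware throughout, and joins two halves of equal size late.

**Alternative 2:** Ring A is taken apart into a three-carbon ketone unit and a three-carbon vinamidinium unit. The ketone is aryloxyacetone A3, which carries the ring B oxygen. The vinamidinium salt A4 carries the ring D side chain (with a ring D bromide) on its central carbon. In the forward direction, base condenses both alpha carbons of A3 with the two termini of A4, two molecules of dimethylamine are lost, and the open tetra-aryl phenol A5 results.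
- Merits: it uses the same logic as the chosen plan, a benzene ring built on an ether oxygen, but with stable, storable partners and mild base. The 1,2,4-pattern follows from connectivity alone, so there is no orientation question. The ring A/ring B ether is made by simple phenol alkylation.
- Weak points: the new ring is built on the unhindered ring B oxygen, where ordinary coupling would have served. The flanked ring C oxygen is still MOM-protected in A5. It must later close the 18-membered ring by Ullmann coupling with the unactivated ring D bromide, so the hardest C–O bond of the molecule becomes the macrocyclisation, after the new ring A phenol has been capped.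
- Comparison: the arene-forming step of Alternative 2 is probably more dependable than step 13, since it needs no sensitive alkynyl ether and carries no regiochemical risk. The chosen plan spends its ring construction on the oxygen where coupling is weakest and keeps the easy ether for the closure.

**Alternative 3:** The same ring A/ring B ether bond that the chosen plan closes is cut, but the forward reaction is an oxidative phenol coupling. Anodic oxidation of the open bis-phenol A6 (ring A as a 2,6-dibromophenol, ring B as a 2,6-dichlorophenol), then reduction with Zn, gives the macrocyclic bromo dichloro dimethyl ether A7.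
- Merits: ring closure at room temperature without copper; the halogen pattern decides which phenol is oxidised and where the oxygen attacks; the ring A phenol emerges free.
- Weak points: four halogens must be installed and three removed afterwards. The electron-rich, trioxygenated ring C is itself open to anodic oxidation. The hindered ring C–O–ring D ether is already present in A6 and must be made by some other means.
- Comparison: Alternative 3 may close the ring more gently than step 15. The chosen plan needs fewer halogen and redox manipulations, takes its single ring A bromine from the commercial aldehyde 15, and gives an answer for the hindered ether.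

Key step: step 13

Remark: olefin 7 is expected as an E/Z mixture and is carried on as such, since step 4 removes the double bond and both isomers converge on 8.

## Route

Step 1
Reactants: 1 4-hydroxybenzyl alcohol
Product: 2 [4-(methoxymethoxy)phenyl]methanol
Conditions: NaH (1.0 equiv), THF–DMF, 0 °C; then MOMCl (1.05 equiv), 0 °C to rt
Reagents that add atoms: chloromethyl methyl ether (MOMCl), COCCl
Why: Williamson-type O-alkylation; one equivalent of NaH deprotonates only the phenol, which is far more acidic than the benzylic alcohol, and the phenoxide should capture MOMCl before the neutral alcohol does.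

Step 2
Reactants: 2 [4-(methoxymethoxy)phenyl]methanol
Product: 4 {[4-(methoxymethoxy)phenyl]methyl}triphenylphosphonium bromide, via benzylic bromide 3 (not isolated)
Conditions: CBr4 (1.05 equiv), PPh3 (1.1 equiv), CH2Cl2, 0 °C; then PPh3 (1.1 equiv), PhMe, 90 °C
Reagents that add atoms: tetrabromomethane, BrC(Br)(Br)Br; triphenylphosphine, c1ccc(cc1)P(c1ccccc1)c1ccccc1
Why: Appel bromination is neutral and spares the acetal; the electron-rich benzylic bromide 3 is not stored but quaternised at once by PPh3 (SN2), and the salt should crystallise from toluene away from Ph3PO and bromoform.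

Step 3
Reactants: 4 {[4-(methoxymethoxy)phenyl]methyl}triphenylphosphonium bromide; 5 2-hydroxy-3,4-dimethoxybenzaldehyde
Product: 7 2,3-dimethoxy-6-{2-[4-(methoxymethoxy)phenyl]ethenyl}phenol (E/Z mixture), via phosphonium ylide 6 (not isolated)
Conditions: 4 (1.3 equiv), KOtBu (2.4 equiv), THF, 0 °C to rt; then aq NH4Cl
Reagents that add atoms: none
Why: Wittig olefination with a semi-stabilised benzylic ylide; the extra base turns the ortho-hydroxy aldehyde into its phenoxide, which still condenses, and the olefin geometry is irrelevant because the double bond is removed next.

Step 4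
Reactants: 7 2,3-dimethoxy-6-{2-[4-(methoxymethoxy)phenyl]ethenyl}phenol (E/Z mixture)
Product: 8 2,3-dimethoxy-6-{2-[4-(methoxymethoxy)phenyl]ethyl}phenol
Conditions: H2 (1 atm), Pd/C, EtOAc, rt
Reagents that add atoms: none
Why: Heterogeneous catalytic hydrogenation of a stilbene; the MOM ether, methyl ethers and free phenol are inert under these conditions and both olefin isomers give the same bibenzyl.

Step 5
Reactants: 8 2,3-dimethoxy-6-{2-[4-(methoxymethoxy)phenyl]ethyl}phenol; 9 trichloroethylene
Product: 11 2-{[(E)-1,2-dichloroethenyl]oxy}-3,4-dimethoxy-1-{2-[4-(methoxymethoxy)phenyl]ethyl}benzene, via dichloroacetylene 10 (not isolated)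
Conditions: K2CO3, DMF, 70 °C
Reagents that add atoms: none
Why: Base-mediated O-vinylation of a phenol with trichloroethylene; dehydrochlorination gives dichloroacetylene in low concentration, the phenoxide adds to it in anti fashion to give the (E)-1,2-dichlorovinyl ether, and this small linear electrophile should reach the oxygen flanked by the methoxy group and the ethylene bridge.

Step 6
Reactants: 11 2-{[(E)-1,2-dichloroethenyl]oxy}-3,4-dimethoxy-1-{2-[4-(methoxymethoxy)phenyl]ethyl}benzene
Product: 14 2-(ethynyloxy)-3,4-dimethoxy-1-{2-[4-(methoxymethoxy)phenyl]ethyl}benzene, via chloroethynyl ether 12 (not isolated), via lithium acetylide 13 (not isolated)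
Conditions: n-BuLi (2.3 equiv), Et2O, –78 to –40 °C; then H2O, –78 °C to rt
Reagents that add atoms: none
Why: Known conversion of 1,2-dichlorovinyl ethers into alkynyl ethers; the first equivalent of n-BuLi causes dehydrochlorination to the chloroalkyne, the second chlorine–lithium exchange, and protonation of the acetylide gives the terminal alkynyl ether, while the MOM and methyl ethers are not metalated at this temperature.

Step 7
Reactants: 15 3-bromo-4-methoxybenzaldehyde
Product: 16 (3-bromo-4-methoxyphenyl)methanol
Conditions: NaBH4, MeOH, 0 °C
Reagents that add atoms: none
Why: Borohydride reduction of an aromatic aldehyde; the aryl bromide and the methyl ether are untouched.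

Step 8
Reactants: 16 (3-bromo-4-methoxyphenyl)methanol
Product: 17 2-bromo-4-(bromomethyl)-1-methoxybenzene
Conditions: PBr3, CH2Cl2, 0 °C
Reagents that add atoms: phosphorus tribromide, BrP(Br)Br
Why: Standard conversion of a benzylic alcohol into the bromide by bromide displacement on the phosphite ester, fast at 0 °C for a para-alkoxybenzyl alcohol.

Step 9
Reactants: 17 2-bromo-4-(bromomethyl)-1-methoxybenzene; 18 propargyl bromide
Product: 20 2-bromo-4-(but-3-yn-1-yl)-1-methoxybenzene, via allenylmagnesium bromide 19 (not isolated)
Conditions: Mg, HgCl2 (cat.), Et2O, 0 °C; then 17, 0 °C to rt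
Reagents that add atoms: none
Why: Propargyl bromide and Mg give allenylmagnesium bromide, which attacks the benzylic bromide through its gamma carbon (SE2' alkylation of a Grignard reagent) to give the homopropargyl arene; aryl bromides do not react with Grignard reagents in the absence of a transition-metal catalyst.

Step 10
Reactants: 20 2-bromo-4-(but-3-yn-1-yl)-1-methoxybenzene; 21 ethyl (Z)-3-iodoacrylate
Product: 22 ethyl (Z)-7-(3-bromo-4-methoxyphenyl)hept-2-en-4-ynoate
Conditions: PdCl2(PPh3)2 (cat.), CuI (cat.), Et3N, THF, rt
Reagents that add atoms: none
Why: Sonogashira coupling; the vinyl iodide adds to zerovalent palladium at room temperature far faster than the electron-rich ortho-methoxy aryl bromide, and the Z geometry of the acrylate should be kept under these mild conditions.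

Step 11
Reactants: 22 ethyl (Z)-7-(3-bromo-4-methoxyphenyl)hept-2-en-4-ynoate
Product: 23 (Z)-7-(3-bromo-4-methoxyphenyl)hept-2-en-4-ynoic acid
Conditions: LiOH, THF–H2O, 0 °C to rt; then aq HCl
Reagents that add atoms: LiOH (lithium hydroxide), [Li+].[OH-]
Why: Saponification of an ethyl ester at or below room temperature; the Z-enyne should not isomerise and the aryl bromide is inert.

Step 12
Reactants: 23 (Z)-7-(3-bromo-4-methoxyphenyl)hept-2-en-4-ynoic acid
Product: 24 6-[2-(3-bromo-4-methoxyphenyl)ethyl]-2H-pyran-2-one
Conditions: ZnBr2 (cat.), THF, rt
Reagents that add atoms: none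
Why: Lewis acid-catalysed 6-endo-dig lactonisation of a (Z)-2-en-4-ynoic acid; ZnBr2 activates the alkyne and the cis carboxyl oxygen adds to the distal alkyne carbon, a known route to 6-alkyl-2-pyrones in preference to the five-membered ylidene butenolide.

Step 13
Reactants: 14 2-(ethynyloxy)-3,4-dimethoxy-1-{2-[4-(methoxymethoxy)phenyl]ethyl}benzene; 24 6-[2-(3-bromo-4-methoxyphenyl)ethyl]-2H-pyran-2-one
Product: 26 2-bromo-4-{2-[3-(2,3-dimethoxy-6-{2-[4-(methoxymethoxy)phenyl]ethyl}phenoxy)phenyl]ethyl}-1-methoxybenzene, via bicyclic lactone 25 (not isolated)
Conditions: 14 (1.3 equiv), degassed o-xylene, BHT (cat.), 140 °C, sealed tube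
Reagents that add atoms: none
Why: The reaction is a thermal Diels–Alder cycloaddition with inverse electron demand between the electron-rich alkynyl ether 14 and the diene C3–C6 of 2-pyrone 24, followed by retro-Diels–Alder loss of CO2 from the bridged lactone 25; the closest known reaction type is the benzannulation of 2-pyrones with heteroatom-substituted alkynes (ynamines, siloxy- and alkoxyalkynes). Ring D is closed by the intermolecular [4+2] step, which forms the bonds from the oxygen-bearing alkyne carbon to C3 and from the terminal alkyne carbon to C6, and it becomes aromatic when the lactone bridge leaves as CO2, which should be fast at the temperature of the cycloaddition. No stereocentre remains, since both bridgehead centres of 25 are lost on aromatisation. The selectivity needed is the meta relation between the ether oxygen and the side chain: the terminal alkyne carbon is the nucleophilic end of the alkynyl ether and C6, the vinylogous acyl position of the lactone, is the electrophilic end of the diene, so bond formation between these two should lead, and the bulk of the doubly ortho-substituted aryloxy group points the same way, towards the unsubstituted C3. The alkynyl ether has no alkyl C–H beta to oxygen, so the retro-ene route to a ketene that limits alkyl alkynyl ethers on heating is closed, and its two ortho substituents should slow self-condensation. The MOM ether, the methyl ethers and the aryl bromide are spectators, and BHT is added against radical oligomerisation of 14.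

Step 14
Reactants: 26 2-bromo-4-{2-[3-(2,3-dimethoxy-6-{2-[4-(methoxymethoxy)phenyl]ethyl}phenoxy)phenyl]ethyl}-1-methoxybenzene
Product: 27 4-[2-(2-{3-[2-(3-bromo-4-methoxyphenyl)ethyl]phenoxy}-3,4-dimethoxyphenyl)ethyl]phenol
Conditions: HCl, MeOH, 45 °C
Reagents that add atoms: none
Why: Acid-catalysed acetal exchange removes the MOM group as dimethoxymethane; aryl methyl ethers, the diaryl ether and the aryl bromide are stable to methanolic HCl.

Step 15
Reactants: 27 4-[2-(2-{3-[2-(3-bromo-4-methoxyphenyl)ethyl]phenoxy}-3,4-dimethoxyphenyl)ethyl]phenol
Product: 28 marchantin H tri-O-methyl ether (18-membered macrocycle; ring A methoxy and ring C dimethoxy)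
Conditions: CuI, N,N-dimethylglycine, Cs2CO3, 1,4-dioxane, 105 °C, 2 mM (slow addition)
Reagents that add atoms: none
Why: Intramolecular Ullmann diaryl ether synthesis; the copper phenoxide of ring B couples with the ring A bromide ortho to the methoxy group, the classical pairing of a para-alkyl phenol with a 3-bromo-4-methoxyphenyl unit for macrocyclic diaryl ethers, and high dilution favours closure of the 18-membered ring over oligomerisation.

Step 16
Reactants: 28 marchantin H tri-O-methyl ether
Product: 29 marchantin H
Conditions: BBr3 (excess), CH2Cl2, –78 °C to rt; then H2O
Reagents that add atoms: none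
Why: BBr3 demethylation; bromide attacks the O-methyl carbon of each boron-complexed aryl methyl ether, the diaryl ethers have no sp3 carbon on oxygen and survive, and hydrolysis of the aryl borates frees the phenol and the catechol.

## Compound list

1 | 4-hydroxybenzyl alcohol | OCc1ccc(O)cc1 | starting material
2 | [4-(methoxymethoxy)phenyl]methanol | COCOc1ccc(CO)cc1 | intermediate
3 | 1-(bromomethyl)-4-(methoxymethoxy)benzene (not isolated) | COCOc1ccc(CBr)cc1 | intermediate
4 | {[4-(methoxymethoxy)phenyl]methyl}triphenylphosphonium bromide | COCOc1ccc(C[P+](c2ccccc2)(c2ccccc2)c2ccccc2)cc1.[Br-] | intermediate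
5 | 2-hydroxy-3,4-dimethoxybenzaldehyde | COc1ccc(C=O)c(O)c1OC | starting material
6 | {[4-(methoxymethoxy)phenyl]methylidene}triphenylphosphorane (ylide, not isolated) | COCOc1ccc(C=P(c2ccccc2)(c2ccccc2)c2ccccc2)cc1 | intermediate
7 | 2,3-dimethoxy-6-{2-[4-(methoxymethoxy)phenyl]ethenyl}phenol (E/Z mixture, double bond geometry not defined) | COCOc1ccc(C=Cc2ccc(OC)c(OC)c2O)cc1 | intermediate
8 | 2,3-dimethoxy-6-{2-[4-(methoxymethoxy)phenyl]ethyl}phenol | COCOc1ccc(CCc2ccc(OC)c(OC)c2O)cc1 | intermediate
9 | trichloroethylene | ClC=C(Cl)Cl | starting material
10 | dichloroacetylene (not isolated) | ClC#CCl | intermediate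
11 | 2-{[(E)-1,2-dichloroethenyl]oxy}-3,4-dimethoxy-1-{2-[4-(methoxymethoxy)phenyl]ethyl}benzene | Cl/C=C(/Cl)Oc1c(OC)c(OC)ccc1CCc1ccc(OCOC)cc1 | intermediate
12 | 2-[(chloroethynyl)oxy]-3,4-dimethoxy-1-{2-[4-(methoxymethoxy)phenyl]ethyl}benzene (not isolated) | ClC#COc1c(OC)c(OC)ccc1CCc1ccc(OCOC)cc1 | intermediate
13 | lithium acetylide of 14 (not isolated) | [Li]C#COc1c(OC)c(OC)ccc1CCc1ccc(OCOC)cc1 | intermediate
14 | 2-(ethynyloxy)-3,4-dimethoxy-1-{2-[4-(methoxymethoxy)phenyl]ethyl}benzene | C#COc1c(OC)c(OC)ccc1CCc1ccc(OCOC)cc1 | intermediate
15 | 3-bromo-4-methoxybenzaldehyde | COc1ccc(C=O)cc1Br | starting material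
16 | (3-bromo-4-methoxyphenyl)methanol | COc1ccc(CO)cc1Br | intermediate
17 | 2-bromo-4-(bromomethyl)-1-methoxybenzene | COc1ccc(CBr)cc1Br | intermediate
18 | propargyl bromide (3-bromoprop-1-yne) | C#CCBr | starting material
19 | allenylmagnesium bromide (not isolated) | C=C=C[Mg]Br | intermediate
20 | 2-bromo-4-(but-3-yn-1-yl)-1-methoxybenzene | COc1ccc(CCC#C)cc1Br | intermediate
21 | ethyl (Z)-3-iodoacrylate | CCOC(=O)/C=C\I | starting material
22 | ethyl (Z)-7-(3-bromo-4-methoxyphenyl)hept-2-en-4-ynoate | CCOC(=O)/C=C\C#CCCc1ccc(OC)c(Br)c1 | intermediate
23 | (Z)-7-(3-bromo-4-methoxyphenyl)hept-2-en-4-ynoic acid | OC(=O)/C=C\C#CCCc1ccc(OC)c(Br)c1 | intermediate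
24 | 6-[2-(3-bromo-4-methoxyphenyl)ethyl]-2H-pyran-2-one | O=c1cccc(CCc2ccc(OC)c(Br)c2)o1 | intermediate
25 | racemic 1-[2-(3-bromo-4-methoxyphenyl)ethyl]-5-(2,3-dimethoxy-6-{2-[4-(methoxymethoxy)phenyl]ethyl}phenoxy)-2-oxabicyclo[2.2.2]octa-5,7-dien-3-one (not isolated) | O=C1OC2(CCc3ccc(OC)c(Br)c3)C=CC1C(Oc1c(OC)c(OC)ccc1CCc1ccc(OCOC)cc1)=C2 | intermediate
26 | 2-bromo-4-{2-[3-(2,3-dimethoxy-6-{2-[4-(methoxymethoxy)phenyl]ethyl}phenoxy)phenyl]ethyl}-1-methoxybenzene | COc1ccc(CCc2cccc(Oc3c(OC)c(OC)ccc3CCc3ccc(OCOC)cc3)c2)cc1Br | intermediate
27 | 4-[2-(2-{3-[2-(3-bromo-4-methoxyphenyl)ethyl]phenoxy}-3,4-dimethoxyphenyl)ethyl]phenol | COc1ccc(CCc2cccc(Oc3c(OC)c(OC)ccc3CCc3ccc(O)cc3)c2)cc1Br | intermediate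
28 | marchantin H tri-O-methyl ether | COc1ccc2cc1Oc1ccc(cc1)CCc1ccc(OC)c(OC)c1Oc1cccc(c1)CC2 | intermediate
29 | marchantin H | Oc1ccc2cc1Oc1ccc(cc1)CCc1ccc(O)c(O)c1Oc1cccc(c1)CC2 | target

## Step count and risks

Total step count: 16. Longest linear sequence: 10 steps (steps 7–12 then 13–16 from 15; equally steps 1–6 then 13–16 from 1).

**Step 13 (key step).** The cycloaddition may be slower than the thermal decay of 14, by oligomerisation or by hydration through traces of acid and water. The cause is that pyrone 24 has no acceptor beyond the lactone carbonyl and an aryloxy alkyne is only moderately electron-rich. A lesser risk is some bond formation in the ortho sense. The fallback gives up the cycloaddition, keeps both halves of the molecule, sets out from 8 and 17 and comes back at 26. Phenol 8 would be O-arylated with 3-iodobenzaldehyde under CuI/picolinic acid/K3PO4 in DMSO, conditions suited to ortho,ortho'-disubstituted phenols, to give 3-(2,3-dimethoxy-6-{2-[4-(methoxymethoxy)phenyl]ethyl}phenoxy)benzaldehyde F1. Bromide 17 and PPh3 would give [(3-bromo-4-methoxyphenyl)methyl]triphenylphosphonium bromide F2. Wittig olefination of F1 with F2 and KOtBu would give 2-bromo-4-{2-[3-(2,3-dimethoxy-6-{2-[4-(methoxymethoxy)phenyl]ethyl}phenoxy)phenyl]ethenyl}-1-methoxybenzene F3 as an E/Z mixture. Diimide reduction (TsNHNH2, NaOAc, aqueous THF, reflux), which spares the aryl bromide, would then give 26.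

**Step 6.** The terminal alkynyl ether may be lost during work-up and purification through hydration or polymerisation on contact with acidic surfaces; metalation next to the MOM group could interfere if the temperature rises. The fallback sets out from 11 and comes back at 14. The acetylide 13 would be quenched with Me3SiCl instead of water to give {[2,3-dimethoxy-6-{2-[4-(methoxymethoxy)phenyl]ethyl}phenoxy]ethynyl}trimethylsilane F4, a C-silylated alkynyl ether that should stand chromatography and storage. TBAF in THF at low temperature, just before step 13, would remove the silyl group to give 14.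

**Step 9.** The Grignard reagent may attack through its alpha carbon, giving the allene isomer, and the reactive para-methoxybenzylic bromide may undergo Wurtz homocoupling. The fallback sets out from 17 and comes back at 20. Alkylation with 1-(trimethylsilyl)propyne/n-BuLi (THF, –78 °C), a stabilised propargyl anion that does not exchange with the aryl bromide, would give [4-(3-bromo-4-methoxyphenyl)but-1-yn-1-yl]trimethylsilane F5. K2CO3 in MeOH would then remove the silyl group to give 20.

**Step 12.** Closure may take the 5-exo course to the ylidene butenolide, or the acid may isomerise to the E form, which cannot lactonise. The fallback sets out from 20 and comes back at 24, passing by 22 and 23. Alkyne 20 and propiolic acid would be combined with the cationic gold catalyst Ph3PAuCl/AgOTf in CH2Cl2. Markovnikov addition of the acid to the alkyne gives the enol ester 4-(3-bromo-4-methoxyphenyl)but-1-en-2-yl prop-2-ynoate F6, which cyclises in the same flask in the 6-endo sense to 24.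

**Step 15.** Intermolecular coupling to oligomers and protodebromination may outrun ring closure, because the bromide is electron-rich and ortho-substituted and the ring to be closed is stiffened by four arenes. The fallback sets out from 27 and comes back at 28. Miyaura borylation (bis(pinacolato)diboron, PdCl2(dppf), KOAc, dioxane) would give 4-[2-(2-{3-[2-(4-methoxy-3-(4,4,5,5-tetramethyl-1,3,2-dioxaborolan-2-yl)phenyl)ethyl]phenoxy}-3,4-dimethoxyphenyl)ethyl]phenol F7. Oxidative Chan–Lam closure (Cu(OAc)2, pyridine, B(OH)3, 4 Å sieves, MeCN, air, high dilution) would then form the same C–O bond at much lower temperature.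

## Further compounds

F1 | step 13 | 3-(2,3-dimethoxy-6-{2-[4-(methoxymethoxy)phenyl]ethyl}phenoxy)benzaldehyde | O=Cc1cccc(Oc2c(OC)c(OC)ccc2CCc2ccc(OCOC)cc2)c1
F2 | step 13 | [(3-bromo-4-methoxyphenyl)methyl]triphenylphosphonium bromide | COc1ccc(C[P+](c2ccccc2)(c2ccccc2)c2ccccc2)cc1Br.[Br-]
F3 | step 13 | 2-bromo-4-{2-[3-(2,3-dimethoxy-6-{2-[4-(methoxymethoxy)phenyl]ethyl}phenoxy)phenyl]ethenyl}-1-methoxybenzene (E/Z mixture) | COc1ccc(C=Cc2cccc(Oc3c(OC)c(OC)ccc3CCc3ccc(OCOC)cc3)c2)cc1Br
F4 | step 6 | {[2,3-dimethoxy-6-{2-[4-(methoxymethoxy)phenyl]ethyl}phenoxy]ethynyl}trimethylsilane | C[Si](C)(C)C#COc1c(OC)c(OC)ccc1CCc1ccc(OCOC)cc1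
F5 | step 9 | [4-(3-bromo-4-methoxyphenyl)but-1-yn-1-yl]trimethylsilane | COc1ccc(CCC#C[Si](C)(C)C)cc1Br
F6 | step 12 | 4-(3-bromo-4-methoxyphenyl)but-1-en-2-yl prop-2-ynoate | C#CC(=O)OC(=C)CCc1ccc(OC)c(Br)c1
F7 | step 15 | 4-[2-(2-{3-[2-(4-methoxy-3-(4,4,5,5-tetramethyl-1,3,2-dioxaborolan-2-yl)phenyl)ethyl]phenoxy}-3,4-dimethoxyphenyl)ethyl]phenol | COc1ccc(CCc2cccc(Oc3c(OC)c(OC)ccc3CCc3ccc(O)cc3)c2)cc1B1OC(C)(C)C(C)(C)O1
A1 | alternative 1 | 19-membered dibenzylic sulfone (CH2–SO2–CH2 between rings B and C) | COc1ccc2cc1Oc1ccc(cc1)CS(=O)(=O)Cc1ccc(OC)c(OC)c1Oc1cccc(c1)CC2
A2 | alternative 1 | marchantin H trimethyl ether | COc1ccc2cc1Oc1ccc(cc1)CCc1ccc(OC)c(OC)c1Oc1cccc(c1)CC2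
A3 | alternative 2 | 1-(4-{2-[3,4-dimethoxy-2-(methoxymethoxy)phenyl]ethyl}phenoxy)propan-2-one | CC(=O)COc1ccc(CCc2ccc(OC)c(OC)c2OCOC)cc1
A4 | alternative 2 | 2-[2-(3-bromophenyl)ethyl]-1,3-bis(dimethylamino)trimethinium hexafluorophosphate | CN(C)C=C(CCc1cccc(Br)c1)C=[N+](C)C.F[P-](F)(F)(F)(F)F
A5 | alternative 2 | open tetra-aryl compound with free ring A phenol and ring D bromide | Oc1ccc(CCc2cccc(Br)c2)cc1Oc1ccc(CCc2ccc(OC)c(OC)c2OCOC)cc1
A6 | alternative 3 | open bis-phenol with 2,6-dibromophenol ring A and 2,6-dichlorophenol ring B | Oc1c(Br)cc(CCc2cccc(Oc3c(OC)c(OC)ccc3CCc3cc(Cl)c(O)c(Cl)c3)c2)cc1Br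
A7 | alternative 3 | bromo dichloro marchantin H dimethyl ether | Oc1c(Br)cc2cc1Oc1c(Cl)cc(cc1Cl)CCc1ccc(OC)c(OC)c1Oc1cccc(c1)CC2
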